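The route rests on making the C6–C7 bond, the bond between the lactone O–CH (C6) and the ring-fusion CH (C7) that is common to the ten-membered carbocycle and the α-methylene-γ-butyrolactone. An open chain ending in an enal (C6) and a 2-(bromomethyl)enoate (C7=C11, C13–Br) is reduced by CrCl2 to an allylchromium species that adds through C7 to the aldehyde. This one operation closes the ten-membered ring, sets C6 and C7, moves the alkene to the exocyclic C11=C13 position and, by acylation of the new alkoxide, closes the lactone. The Z-C1=C10 alkene, both esters and the silylated C8 carbinol are installed beforehand.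

Key step: step 19

Remark: atom labels follow the target throughout (ring C1–C10 with C14 methyl on C10, angelate on C2, C15 acetoxymethyl on C4, lactone oxygen on C6, ring fusion C7, hydroxyl on C8; C11/C12/C13 = lactone α-carbon, carbonyl, exocyclic methylene), and the ring-closed hydroxy ester of step 19 is assumed to lactonise in the flask.

Step 1
Reactants: 1 (S)-glycidol
Product: 2 (R)-4-methoxybenzyl glycidyl ether
Conditions: NaH, PMBCl, Bu4NI (cat.), THF, 0 °C → rt
Reagents that add atoms: 4-methoxybenzyl chloride, COc1ccc(CCl)cc1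
Why: Williamson etherification of the primary alkoxide leaves the stereocentre untouched (the descriptor changes from S to R only through CIP priorities) and installs the oxidatively removable group for the future C7 oxygen.

Step 2
Reactants: 2 (R)-4-methoxybenzyl glycidyl ether
Product: 3 (2R)-1-(4-methoxybenzyloxy)pent-4-yn-2-ol
Conditions: LiC≡CH·H2NCH2CH2NH2, DMSO, 0 °C → rt
Reagents that add atoms: lithium acetylide–ethylenediamine complex, [Li]C#C.NCCN
Why: SN2 opening of the terminal epoxide at its unsubstituted carbon (C9) by the acetylide keeps the C8 configuration from glycidol and gives the homopropargylic alcohol.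

Step 3
Reactants: 3 (2R)-1-(4-methoxybenzyloxy)pent-4-yn-2-ol
Product: 4 TBS ether of 3, (2R)-2-(tert-butyldimethylsilyloxy)-1-(4-methoxybenzyloxy)pent-4-yne
Conditions: TBSCl, imidazole, DMF, rt
Reagents that add atoms: tert-butyldimethylsilyl chloride, CC(C)(C)[Si](C)(C)Cl
Why: Standard silylation of the secondary C8 alcohol gives a robust, non-chelating ether that is meant to stay until the last step.

Step 4
Reactants: 4 TBS ether of 3
Product: 5 (5R)-5-(TBSO)-6-(PMBO)hex-2-ynal
Conditions: n-BuLi, THF, −78 °C; DMF, −78 → 0 °C; inverse quench into cold aq KH2PO4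
Reagents that add atoms: N,N-dimethylformamide, CN(C)C=O
Why: Formylation of the lithium acetylide with DMF gives the ynal (C2 aldehyde), and the buffered inverse quench prevents conjugate addition of the liberated dimethylamine.

Step 5
Reactants: 5 (5R)-5-(TBSO)-6-(PMBO)hex-2-ynal
Product: 6 (4S,8R)-8-(TBSO)-9-(PMBO)nona-1,5-diyn-4-ol
Conditions: (−)-Ipc2B–CH=C=CH2 (from (+)-α-pinene), Et2O, −100 → −78 °C; then NaOH, H2O2, 0 °C
Reagents that add atoms: (−)-B-allenyldiisopinocampheylborane, C=C=CB([C@@H]1C[C@@H]2C[C@H]([C@H]1C)C2(C)C)[C@@H]1C[C@@H]2C[C@H]([C@H]1C)C2(C)C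
Why: Reagent-controlled asymmetric allenylboration (SE2' through a six-membered chair) forms the C2–C3 bond and the homopropargylic alcohol, the isopinocampheyl groups from (+)-α-pinene being expected to direct attack to the Si face of the aldehyde so that C2 is set as S independently of the remote C8 centre.

Step 6
Reactants: 6 (4S,8R)-8-(TBSO)-9-(PMBO)nona-1,5-diyn-4-ol
Product: 7 (4S,5Z,8R)-8-(TBSO)-9-(PMBO)-6-methylnon-5-en-1-yn-4-ol
Conditions: MeMgBr (6 equiv), THF, 0 °C; then Fe(acac)3 (20 mol%), −78 → 0 °C; aq NH4Cl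
Reagents that add atoms: methylmagnesium bromide, C[Mg]Br
Why: Alkoxide-directed iron-catalysed syn-carbomagnesiation of the propargylic alcohol puts the methyl group on the distal carbon C10 and magnesium on C1, so that protonation should give the Z-trisubstituted allylic alcohol (C2 and C9 cis), while the terminal alkyne is shielded as its magnesium acetylide.

Step 7
Reactants: 7 (4S,5Z,8R)-8-(TBSO)-9-(PMBO)-6-methylnon-5-en-1-yn-4-ol
Product: 8 (5S,6Z,9R)-9-(TBSO)-10-(PMBO)-7-methyldec-6-en-2-yne-1,5-diol
Conditions: n-BuLi (2.2 equiv), THF, −78 → −20 °C; (CH2O)n, → rt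
Reagents that add atoms: formaldehyde (as paraformaldehyde), C=O
Why: The alkoxide/acetylide dianion adds to formaldehyde at carbon only, giving the propargylic alcohol (C6) needed to direct the next step.

Step 8
Reactants: 8 (5S,6Z,9R)-9-(TBSO)-10-(PMBO)-7-methyldec-6-en-2-yne-1,5-diol
Product: 9 (2Z,5S,6Z,9R)-9-(TBSO)-3-iodo-10-(PMBO)-7-methyldeca-2,6-diene-1,5-diol
Conditions: NaAlH2(OCH2CH2OMe)2, THF, 0 °C → rt; EtOAc; then I2, −78 → 0 °C
Reagents that add atoms: iodine, [I][I]
Why: Alkoxide-directed trans-hydroalumination of the propargylic alcohol delivers hydride to C5 and aluminium to C4 in a five-membered alanate, and iodinolysis with retention should give the vinyl iodide with iodine cis to the C6 carbinol carbon, which fixes the C4=C5 geometry; the isolated C1=C10 alkene is not reduced.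

Step 9
Reactants: 9 iodo diol
Product: 10 (2Z,5S,6Z,9R)-1,9-bis(TBSO)-3-iodo-10-(PMBO)-7-methyldeca-2,6-dien-5-ol
Conditions: TBSCl (1.05 equiv), imidazole, CH2Cl2, −20 °C
Reagents that add atoms: tert-butyldimethylsilyl chloride, CC(C)(C)[Si](C)(C)Cl
Why: The unhindered primary allylic C6 hydroxyl is silylated much faster than the flanked secondary C2 hydroxyl, which keeps C6 masked until the aldehyde is needed.

Step 10
Reactants: 10 iodo alcohol
Product: 11 (2Z,5S,6Z,9R)-1,9-bis(TBSO)-3-(hydroxymethyl)-10-(PMBO)-7-methyldeca-2,6-dien-5-ol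
Conditions: Bu3SnCH2OH, Pd(PPh3)4 (10 mol%), dioxane, 95 °C
Reagents that add atoms: (tributylstannyl)methanol, CCCC[Sn](CO)(CCCC)CCCC
Why: Stille coupling transfers the hydroxymethyl group (C15) to C4 with retention of alkene geometry, so C15 ends cis to C6 as in the target, and it is run before any allylic ester is present so that zerovalent palladium finds no ionisable group.

Step 11
Reactants: 11 diol
Product: 12 primary (C15) acetate of 11
Conditions: AcCl, 2,4,6-collidine, CH2Cl2, −78 °C
Reagents that add atoms: acetyl chloride, CC(=O)Cl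
Why: Acetyl chloride with a hindered pyridine base at low temperature acetylates the primary allylic alcohol selectively over the secondary C2 alcohol.

Step 12
Reactants: 12 hydroxy acetate
Product: 13 fully protected chain, C2 angelate of 12
Conditions: angelic acid, 2,4,6-Cl3C6H2COCl, Et3N, toluene, rt; then 12, 80 °C (no DMAP)
Reagents that add atoms: angelic acid, C/C=C(/C)C(=O)O
Why: Yamaguchi mixed-anhydride esterification without a nucleophilic catalyst acylates the secondary alcohol with retention at C2 and avoids the isomerisation of angelate to tiglate that acylpyridinium intermediates cause.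

Step 13
Reactants: 13 fully protected chain
Product: 14 primary C7 alcohol (13 without the PMB group)
Conditions: DDQ, CH2Cl2/pH 7 buffer, 0 °C
Reagents that add atoms: none
Why: Oxidative cleavage of the 4-methoxybenzyl ether by DDQ leaves silyl ethers, both esters and the trisubstituted alkenes untouched, and the buffer suppresses silyl migration from O8.

Step 14
Reactants: 14 primary alcohol
Product: 15 α-silyloxy aldehyde (C7 aldehyde)
Conditions: Dess–Martin periodinane, NaHCO3, CH2Cl2, 0 °C → rt
Reagents that add atoms: none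
Why: Buffered Dess–Martin oxidation gives the aldehyde under non-basic conditions that should not epimerise the adjacent C8 centre.

Step 15
Reactants: 15 α-silyloxy aldehyde
Product: 16 Morita–Baylis–Hillman adduct (C7 carbinol, both epimers)
Conditions: methyl acrylate (neat, excess), DABCO (1 equiv), rt, 3–5 d
Reagents that add atoms: methyl acrylate, C=CC(=O)OC
Why: The Morita–Baylis–Hillman reaction attaches C11–C13 to the activated α-oxygenated aldehyde, and the new C7 carbinol centre may form as a mixture because it is erased in the next step.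

Step 16
Reactants: 16 Morita–Baylis–Hillman adduct
Product: 17 (Z)-2-(bromomethyl)enoate (C7=C11, C13–Br)
Conditions: NBS, Me2S, CH2Cl2, 0 °C → rt
Reagents that add atoms: N-bromosuccinimide, O=C1CCC(=O)N1Br
Why: Activation of the allylic alcohol as an alkoxysulfonium salt and SN2' displacement by bromide gives the conjugated, thermodynamically preferred (Z)-2-(bromomethyl)enoate from both C7 epimers.

Step 17
Reactants: 17 allylic bromide
Product: 18 primary allylic C6 alcohol
Conditions: HF·pyridine, pyridine, THF, 0 °C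
Reagents that add atoms: none
Why: Buffered HF·pyridine cleaves the unhindered primary allylic silyl ether much faster than the secondary C8 silyl ether and does not touch the allylic bromide or the esters.

Step 18
Reactants: 18 allylic alcohol
Product: 19 enal bromide (cyclisation precursor)
Conditions: MnO2, CH2Cl2, rt
Reagents that add atoms: none
Why: Neutral allylic oxidation with MnO2 gives the enal without isomerising the C4=C5 bond and without affecting the allylic bromide.

Step 19
Reactants: 19 enal bromide
Product: 21 O8-TBS ether of the target lactone, via ring-closed hydroxy ester 20 (not isolated)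
Conditions: CrCl2 (8 equiv), THF, 0.002 M, slow addition of 19 over 10 h, rt; then 40 °C, 2 h
Reagents that add atoms: none
Why: Two equivalents of CrCl2 reduce the C13–Br bond to an allylchromium species of trivalent chromium, which adds through its γ-carbon C7 to the C6 aldehyde in a chair-like six-membered transition state (Cr–O=C6···C7=C11–C13), forming the C6–C7 bond while the alkene moves to C11=C13, and the chromium alkoxide of 20 then acylates the methyl ester to give the lactone. The closest known reaction type is the chromium-mediated intramolecular Barbier (Nozaki–Hiyama) allylation of ω-formyl 2-(bromomethyl)enoates, which is established for ten-membered carbocycles of this terpenoid family. The carbocycle closes in a 10-exo-trig mode at the aldehyde carbon with allylic transposition of the nucleophile, and the lactone closes by a 5-exo-trig acyl substitution. C6 and C7 should be set together as the anti pair (trans-lactone) because the allylchromium can equilibrate to the isomer with C8 trans to C13 and both chain bonds (C5 on C6, C8 on C7) then sit equatorial in the chair; the face of C7 is chosen by the C8 stereocentre, whose C–H bond eclipses the C7=C11 bond to avoid allylic 1,3-strain so that the C8–C9 bond lies anti to the incoming aldehyde and the silyloxy group points outwards, which corresponds to the target configuration at C6 and C7. The step needs cyclisation to beat oligomerisation and simple reduction, which high dilution with slow addition and the chain-folding Z-C1=C10 and C4=C5 alkenes should secure, and it needs γ- and anti-selectivity, the first inherent to allylchromium reagents and the second supported by the bulky, non-chelating silyl ether on O8. The allylic acetate, the angelate and the silyl ether are inert to divalent chromium.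

Step 20
Reactants: 21 O8-TBS ether of the target lactone
Product: 22 target CNP0129394.1
Conditions: HF·pyridine, THF, 0 °C → rt
Reagents that add atoms: none
Why: Fluoride-mediated desilylation under weakly acidic conditions frees the C8 hydroxyl without acyl migration, translactonisation or conjugate addition to the α-methylene lactone.

Compound list
1 | (S)-glycidol | OC[C@H]1CO1 | starting material
2 | (R)-4-methoxybenzyl glycidyl ether | COc1ccc(COC[C@H]2CO2)cc1 | intermediate
3 | (2R)-1-(4-methoxybenzyloxy)pent-4-yn-2-ol | C#CC[C@@H](O)COCc1ccc(OC)cc1 | intermediate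
4 | (2R)-2-(tert-butyldimethylsilyloxy)-1-(4-methoxybenzyloxy)pent-4-yne | C#CC[C@@H](O[Si](C)(C)C(C)(C)C)COCc1ccc(OC)cc1 | intermediate
5 | (5R)-5-(TBSO)-6-(PMBO)hex-2-ynal | O=CC#CC[C@@H](O[Si](C)(C)C(C)(C)C)COCc1ccc(OC)cc1 | intermediate
6 | (4S,8R)-8-(TBSO)-9-(PMBO)nona-1,5-diyn-4-ol | C#CC[C@H](O)C#CC[C@@H](O[Si](C)(C)C(C)(C)C)COCc1ccc(OC)cc1 | intermediate
7 | (4S,5Z,8R)-8-(TBSO)-9-(PMBO)-6-methylnon-5-en-1-yn-4-ol | C#CC[C@H](O)/C=C(/C)C[C@@H](O[Si](C)(C)C(C)(C)C)COCc1ccc(OC)cc1 | intermediate
8 | (5S,6Z,9R)-9-(TBSO)-10-(PMBO)-7-methyldec-6-en-2-yne-1,5-diol | OCC#CC[C@H](O)/C=C(/C)C[C@@H](O[Si](C)(C)C(C)(C)C)COCc1ccc(OC)cc1 | intermediate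
9 | (2Z,5S,6Z,9R)-9-(TBSO)-3-iodo-10-(PMBO)-7-methyldeca-2,6-diene-1,5-diol | OC/C=C(\I)C[C@H](O)/C=C(/C)C[C@@H](O[Si](C)(C)C(C)(C)C)COCc1ccc(OC)cc1 | intermediate
10 | (2Z,5S,6Z,9R)-1,9-bis(TBSO)-3-iodo-10-(PMBO)-7-methyldeca-2,6-dien-5-ol | CC(C)(C)[Si](C)(C)OC/C=C(\I)C[C@H](O)/C=C(/C)C[C@@H](O[Si](C)(C)C(C)(C)C)COCc1ccc(OC)cc1 | intermediate
11 | (2Z,5S,6Z,9R)-1,9-bis(TBSO)-3-(hydroxymethyl)-10-(PMBO)-7-methyldeca-2,6-dien-5-ol | CC(C)(C)[Si](C)(C)OC/C=C(\CO)C[C@H](O)/C=C(/C)C[C@@H](O[Si](C)(C)C(C)(C)C)COCc1ccc(OC)cc1 | intermediate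
12 | C15 acetate of 11 (free C2 hydroxyl; 2S,8R; 1(10)Z,4Z) | CC(C)(C)[Si](C)(C)OC/C=C(\COC(C)=O)C[C@H](O)/C=C(/C)C[C@@H](O[Si](C)(C)C(C)(C)C)COCc1ccc(OC)cc1 | intermediate
13 | C2 angelate of 12: chain with 6-OTBS, 15-OAc, 2-OAng, 8-OTBS, 7-OPMB (2S,8R; 1(10)Z,4Z) | CC(C)(C)[Si](C)(C)OC/C=C(\COC(C)=O)C[C@H](OC(=O)/C(C)=C\C)/C=C(/C)C[C@@H](O[Si](C)(C)C(C)(C)C)COCc1ccc(OC)cc1 | intermediate
14 | primary C7 alcohol (13 without PMB; 2S,8R) | CC(C)(C)[Si](C)(C)OC/C=C(\COC(C)=O)C[C@H](OC(=O)/C(C)=C\C)/C=C(/C)C[C@@H](O[Si](C)(C)C(C)(C)C)CO | intermediate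
15 | C7 aldehyde (α-silyloxy aldehyde; 2S,8R) | CC(C)(C)[Si](C)(C)OC/C=C(\COC(C)=O)C[C@H](OC(=O)/C(C)=C\C)/C=C(/C)C[C@@H](O[Si](C)(C)C(C)(C)C)C=O | intermediate
16 | Morita–Baylis–Hillman adduct: methyl 2-methylene-3-hydroxy ester at C11/C7 (2S,8R; C7 epimers) | CC(C)(C)[Si](C)(C)OC/C=C(\COC(C)=O)C[C@H](OC(=O)/C(C)=C\C)/C=C(/C)C[C@@H](O[Si](C)(C)C(C)(C)C)C(O)C(=C)C(=O)OC | intermediate
17 | (Z)-2-(bromomethyl)enoate with 6-OTBS (2S,8R; C7=C11 Z) | CC(C)(C)[Si](C)(C)OC/C=C(\COC(C)=O)C[C@H](OC(=O)/C(C)=C\C)/C=C(/C)C[C@@H](O[Si](C)(C)C(C)(C)C)/C=C(\CBr)C(=O)OC | intermediate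
18 | primary allylic C6 alcohol of 17 (2S,8R) | OC/C=C(\COC(C)=O)C[C@H](OC(=O)/C(C)=C\C)/C=C(/C)C[C@@H](O[Si](C)(C)C(C)(C)C)/C=C(\CBr)C(=O)OC | intermediate
19 | enal bromide: C6 aldehyde, C13 bromide, methyl ester (2S,8R; 1(10)Z,4Z,7(11)Z) | O=C/C=C(\COC(C)=O)C[C@H](OC(=O)/C(C)=C\C)/C=C(/C)C[C@@H](O[Si](C)(C)C(C)(C)C)/C=C(\CBr)C(=O)OC | intermediate
20 | ring-closed hydroxy ester: ten-membered carbocycle with 6-OH and 7-(1-methoxycarbonylvinyl), 8-OTBS (2S,6R,7S,8R; 7S only because the silyloxy branch outranks C6) | C=C(C(=O)OC)[C@H]1[C@H](O)/C=C(\COC(C)=O)C[C@H](OC(=O)/C(C)=C\C)/C=C(/C)C[C@H]1O[Si](C)(C)C(C)(C)C | intermediate (not isolated)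
21 | O8-TBS ether of the target: trans-fused 12,6-olide (2S,6R,7S,8R; same spatial arrangement as the target) | C=C1C(=O)O[C@@H]2/C=C(\COC(C)=O)C[C@H](OC(=O)/C(C)=C\C)/C=C(/C)C[C@@H](O[Si](C)(C)C(C)(C)C)[C@@H]12 | intermediate
22 | CNP0129394.1: (2S,6R,7R,8R)-15-acetoxy-2-angeloyloxy-8-hydroxy-1(10)Z,4Z,11(13)-triene-12,6-olide (labels as in the remark) | C=C1C(=O)O[C@@H]2/C=C(\COC(C)=O)C[C@H](OC(=O)/C(C)=C\C)/C=C(/C)C[C@@H](O)[C@@H]12 | target

Total step count: 20. Longest linear sequence: 20 steps (fully linear from (S)-glycidol).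

Steps most likely to fail

Step 19 (key step). What may go wrong is addition of the allylchromium to the other face of C7 (wrong relation to C8), syn addition leading to the cis-lactone, or intermolecular coupling and simple reduction of the C–Br bond.

Step 6. What may go wrong is carbometalation of the second alkyne as well, incomplete conversion, or loss of the syn course so that the C1=C10 geometry is mixed. The fallback builds the Z-alkene by cuprate addition before C2 is made. It sets out from 4 and comes back at 7. Alkyne 4 is carboxylated (n-BuLi, ClCO2Me, −78 °C) to the ynoate F1. Me2CuLi at −78 °C with a cold methanol quench adds syn and gives the (Z)-enoate F2. i-Bu2AlH reduces it to the (Z)-allylic alcohol F3, and MnO2 gives the (Z)-enal F4. The allenylborane of step 5 then adds to F4 to give 7 directly.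

Step 10. What may go wrong is slow transfer of the hydroxymethyl group from tin, with competing butyl transfer or loss of iodine by protonation. The fallback brings in C15 as carbon monoxide. It sets out from 10 and comes back at 11. Carbonylative lactonisation of 10 (CO, Pd(PPh3)4, Et3N, MeCN, 60 °C) traps the acylpalladium with the C2 hydroxyl and gives the α-alkylidene-γ-butyrolactone F5 with the alkene geometry retained. i-Bu2AlH at −78 → 0 °C reduces the lactone to diol 11.

Further compounds
F1 | step 6 | methyl (5R)-5-(TBSO)-6-(PMBO)hex-2-ynoate | COC(=O)C#CC[C@@H](O[Si](C)(C)C(C)(C)C)COCc1ccc(OC)cc1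
F2 | step 6 | methyl (2Z,5R)-5-(TBSO)-6-(PMBO)-3-methylhex-2-enoate | COC(=O)/C=C(/C)C[C@@H](O[Si](C)(C)C(C)(C)C)COCc1ccc(OC)cc1
F3 | step 6 | (2Z,5R)-5-(TBSO)-6-(PMBO)-3-methylhex-2-en-1-ol | OC/C=C(/C)C[C@@H](O[Si](C)(C)C(C)(C)C)COCc1ccc(OC)cc1
F4 | step 6 | (2Z,5R)-5-(TBSO)-6-(PMBO)-3-methylhex-2-enal | O=C/C=C(/C)C[C@@H](O[Si](C)(C)C(C)(C)C)COCc1ccc(OC)cc1
F5 | step 10 | α-[(Z)-2-(TBSO)ethylidene]-γ-butyrolactone closed between C15 and O2 (2S,8R) | CC(C)(C)[Si](C)(C)OC/C=C1/C[C@@H](/C=C(/C)C[C@@H](O[Si](C)(C)C(C)(C)C)COCc2ccc(OC)cc2)OC1=O
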